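Numbering used throughout: bicyclo[3.2.1]octane core with C1 (prenyl bridgehead), C2 (C=O), C3 (acyl-bearing carbon), C4 (enol carbon), C5 (methyl bridgehead), C6 (CH–CMe2OH), C7 (CH2), C8 (bridging C=O).
Retrosynthetic cuts, in order: C2–C3 and C3–C4 (C3 and its isobutyryl group leave as 3-methylbutan-2-one, C2 becomes a methyl ester, C4 a γ-lactone closed by the C6 side-chain oxygen); then C5–CH3; then C1–C7 and C5–C8 together.
Enabling feature: in the cyclopentanone ring C1–C7–C6–C5–C8 the side-chain oxygen on C6 lies on the same face as C4. Tied to C4 as a lactone (a ring the target lacks), it makes C5 an enolisable lactone α-carbon and, with bromine on C7, turns C5–C6–C7 into a donor/acceptor three-carbon unit that matches the donor/acceptor pair C1/C8 of a prenylmalonate.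
Forward order: conjugate addition to a butenolide sets C6; HBr transposes the lactone and places bromine on C7; alkylation/Dieckmann closes the cyclopentanone; C5 is methylated; a double Claisen condensation with 3-methylbutan-2-one opens the lactone, closes the six-membered ring and frees the tertiary alcohol.
Stereochemistry: C6 from the rhodium/BINAP-catalysed addition; C5 relayed through the obligatory cis fusion of lactone and cyclopentanone; C1 from the choice between two diastereotopic esters in the Dieckmann closure, then locked by the bicycle.
Key step: step 4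

Assumption: the target is drawn as one enol tautomer of a β-triketone; the tautomers interconvert, so the route aims at the compound as its equilibrium mixture.
Assumption: (S)-BINAP is taken to give (S)-3 by analogy with cyclic enones and unsaturated lactones; if the sense proves opposite, (R)-BINAP is used.

Step 1
Reactants: 1 furan-2(5H)-one; 2 potassium trifluoro(prop-1-en-2-yl)borate
Product: 3 (4S)-4-(prop-1-en-2-yl)oxolan-2-one
Conditions: [Rh(cod)2]PF6 (3 mol%, cod = cycloocta-1,5-diene), (S)-BINAP (3.3 mol%), toluene–H2O (20:1), 105 °C
Reagents that add atoms: none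
Why: Rhodium-catalysed asymmetric conjugate addition of an alkenylboron reagent to a butenolide (Hayashi–Miyaura reaction) should set the only catalysis-derived stereocentre (the later C6) by enantioface-selective insertion of the butenolide into the alkenyl–rhodium bond under control of the BINAP ligand.

Step 2
Reactants: 3 (4S)-4-(prop-1-en-2-yl)oxolan-2-one
Product: 4 (4S)-4-(bromomethyl)-5,5-dimethyloxolan-2-one
Conditions: HBr (33% in AcOH), 0 °C → rt
Reagents that add atoms: hydrogen bromide, SMILES Br
Why: Markovnikov protonation of the isopropenyl group gives a tertiary cation that the lactone carbonyl oxygen captures, and bromide opens the resulting bicyclic dioxolan-2-ylium ion at its primary O–CH2 carbon (the SN2 event known from the HBr cleavage of γ-butyrolactone to 4-bromobutanoic acid), so the lactone is transposed onto the new CMe2–O centre while no bond to the stereocentre is touched.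

Step 3
Reactants: 5 dimethyl propanedioate (dimethyl malonate); 6 1-bromo-3-methylbut-2-ene (prenyl bromide)
Product: 7 dimethyl 2-(3-methylbut-2-en-1-yl)propanedioate
Conditions: NaH (1.0 equiv), THF, 0 °C; 6 (0.9 equiv), 0 °C → rt
Reagents that add atoms: none
Why: Malonic ester C-alkylation (SN2 of the sodium enolate on a primary allylic bromide) with the bromide as limiting reagent to suppress dialkylation; no stereocentre is formed.

Step 4
Reactants: 4 (4S)-4-(bromomethyl)-5,5-dimethyloxolan-2-one; 7 dimethyl 2-(3-methylbut-2-en-1-yl)propanedioate
Product: 9 methyl (3aS,5R,6aS)-3,3-dimethyl-5-(3-methylbut-2-en-1-yl)-1,6-dioxohexahydro-1H-cyclopenta[c]furan-5-carboxylate, via alkylated malonate 8 (not isolated)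
Conditions: NaH (1.2 equiv), 7 (1.3 equiv), THF–DMF (3:1), 0 °C; 4 (1.0 equiv), NaI (0.2 equiv), 65 °C; then KOt-Bu (1.3 equiv), −20 → 0 °C; aq. HCl
Reagents that add atoms: none
Why: The sodium enolate of 7 displaces bromide from the CH2Br carbon of 4 (SN2, assisted by iodide), forming the C1–C7 bond (target numbering) and the fully substituted malonate 8, whose only acidic C–H is the lactone α-CH2; KOt-Bu then makes the lactone enolate, which attacks one of the two ester groups (Dieckmann condensation) to form the C5–C8 bond, and deprotonation of the new β-keto lactone pulls the closure forward. The closest known reaction type is the classical malonate alkylation–Dieckmann (Perkin) synthesis of 2-oxocyclopentanecarboxylates, used here as a formal [3+2] union of a 1,3-donor/acceptor unit with a 1,2-donor/acceptor unit. The one ring that closes is the cyclopentanone, by 5-(enolexo)-exo-trig attack of the enolate carbon on the ester carbonyl. Because the enolate carbon and the tether both belong to the lactone ring, the new ring can only be cis-fused, so C6a (the later C5) is set by C3a (the later C6), itself from step 1. The quaternary centre C5 of 9 (the later C1) is set by the choice between the two diastereotopic esters: the transition state that places the flat spectator ester on the concave face beside the endo methyl of the CMe2 group and the bulkier prenyl CH2 on the open convex face should be the lower one. The step needs C-alkylation to precede any enolisation of 4 (whose enolate would close a cyclopropane) and needs the malonate carbon to stay away from the lactone carbonyl; the first is secured by using only the weakly basic malonate anion until the bromide is consumed, the second by the prenyl group, which leaves that carbon without a proton.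

Step 5
Reactants: 9 methyl (3aS,5R,6aS)-3,3-dimethyl-5-(3-methylbut-2-en-1-yl)-1,6-dioxohexahydro-1H-cyclopenta[c]furan-5-carboxylate
Product: 10 methyl (3aS,5R,6aS)-3,3,6a-trimethyl-5-(3-methylbut-2-en-1-yl)-1,6-dioxohexahydro-1H-cyclopenta[c]furan-5-carboxylate
Conditions: K2CO3, MeI, acetone, rt
Reagents that add atoms: iodomethane, SMILES CI
Why: C-Alkylation of the potassium enolate of the β-keto lactone at its ring-fusion carbon (acetoacetic-ester-type alkylation) installs the C5 methyl group, and since only the cis-fused bicycle can form, the configuration at C6a follows from C3a.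

Step 6
Reactants: 10 methyl (3aS,5R,6aS)-3,3,6a-trimethyl-5-(3-methylbut-2-en-1-yl)-1,6-dioxohexahydro-1H-cyclopenta[c]furan-5-carboxylate; 11 3-methylbutan-2-one
Product: 13 (1R,5R,6S)-4-hydroxy-6-(2-hydroxypropan-2-yl)-5-methyl-1-(3-methylbut-2-en-1-yl)-3-(2-methylpropanoyl)bicyclo[3.2.1]oct-3-ene-2,8-dione, via ring-opened diketone 12 (not isolated)
Conditions: 11 (2.5 equiv), LiN(i-Pr)2 (2.5 equiv), THF, −78 °C; 10, −78 °C → rt, then 45 °C; aq. HCl
Reagents that add atoms: none
Why: The kinetic lithium enolate of the methyl ketone is acylated by the γ-lactone (crossed Claisen condensation, which releases the tertiary alkoxide) and the carbon of the resulting 1,3-diketonate is then acylated by the cis-disposed methyl ester to close the six-membered ring, as in the diester-plus-methyl-ketone synthesis of 2-acylcycloalkane-1,3-diones, the sequence being driven by formation of the acidic enolised triketone, with all three stereocentres already in place and addition of the enolate to the hindered, non-enolisable ketone (the later C8) expected to be reversible.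

Compound list
1 | furan-2(5H)-one | O=C1OCC=C1 | starting material
2 | potassium trifluoro(prop-1-en-2-yl)borate | [K+].C=C(C)[B-](F)(F)F | starting material
3 | (4S)-4-(prop-1-en-2-yl)oxolan-2-one | CC(=C)[C@H]1COC(=O)C1 | intermediate
4 | (4S)-4-(bromomethyl)-5,5-dimethyloxolan-2-one | BrC[C@H]1CC(=O)OC1(C)C | intermediate
5 | dimethyl propanedioate | COC(=O)CC(=O)OC | starting material
6 | 1-bromo-3-methylbut-2-ene | CC(C)=CCBr | starting material
7 | dimethyl 2-(3-methylbut-2-en-1-yl)propanedioate | COC(=O)C(CC=C(C)C)C(=O)OC | intermediate
8 | dimethyl 2-{[(3S)-2,2-dimethyl-5-oxooxolan-3-yl]methyl}-2-(3-methylbut-2-en-1-yl)propanedioate (alkylated malonate, not isolated) | COC(=O)C(CC=C(C)C)(C[C@H]1CC(=O)OC1(C)C)C(=O)OC | intermediate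
9 | methyl (3aS,5R,6aS)-3,3-dimethyl-5-(3-methylbut-2-en-1-yl)-1,6-dioxohexahydro-1H-cyclopenta[c]furan-5-carboxylate | CC(C)=CC[C@@]1(C(=O)OC)C[C@@H]2C(C)(C)OC(=O)[C@@H]2C1=O | intermediate
10 | methyl (3aS,5R,6aS)-3,3,6a-trimethyl-5-(3-methylbut-2-en-1-yl)-1,6-dioxohexahydro-1H-cyclopenta[c]furan-5-carboxylate | CC(C)=CC[C@@]1(C(=O)OC)C[C@@H]2C(C)(C)OC(=O)[C@]2(C)C1=O | intermediate
11 | 3-methylbutan-2-one | CC(=O)C(C)C | starting material
12 | methyl (1R,3S,4R)-3-(2-hydroxypropan-2-yl)-4-methyl-1-(3-methylbut-2-en-1-yl)-4-(4-methyl-3-oxopentanoyl)-5-oxocyclopentane-1-carboxylate (ring-opened diketone, not isolated, present as its lithium salts) | CC(C)=CC[C@@]1(C(=O)OC)C[C@H](C(C)(C)O)[C@](C)(C(=O)CC(=O)C(C)C)C1=O | intermediate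
13 | (1R,5R,6S)-4-hydroxy-6-(2-hydroxypropan-2-yl)-5-methyl-1-(3-methylbut-2-en-1-yl)-3-(2-methylpropanoyl)bicyclo[3.2.1]oct-3-ene-2,8-dione | CC(C)=CC[C@@]12C[C@H](C(C)(C)O)[C@@](C)(C1=O)C(O)=C(C(=O)C(C)C)C2=O | target

Total step count: 6. Longest linear sequence: 5 steps (steps 1, 2, 4, 5, 6).

Steps most likely to fail

1. Step 4. The substitution at the β-branched primary carbon may be slow, and, more seriously, the ring closure may discriminate poorly between the two ester groups, so that the centre next to the prenyl group forms with low selectivity (the wrong epimer cannot close the last ring). The fallback sets the prenyl-bearing centre by alkylation of the finished bicycle instead; it sets out from 4 and 5 and comes back to the route at 10. Dimethyl malonate 5 (in excess; NaH, NaI, DMF, 60 °C) is alkylated with 4 to the mono-alkylated malonate F1. Its sodium enolate is C-acylated with methyl chloroformate to the triester F2, in which the malonate carbon carries three identical esters, so no stereocentre arises there. Dieckmann closure (KOt-Bu, THF, 0 °C) gives the geminal diester keto lactone F3, and iodomethane added to the same flask methylates the ring-fusion carbon to the methylated geminal diester F4. Krapcho demethoxycarbonylation (LiCl, wet DMSO, 110 °C) removes one ester and gives the β-keto ester F5. C-Alkylation of its potassium enolate with 6 (K2CO3, acetone) should bring the prenyl group in from the convex face, away from the lactone ring, and returns to 10.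

2. Step 6. The ketone enolate may add to the ring ketone of 10 and the adduct may fragment by carbon–carbon cleavage (retro-Claisen), and the second acylation of the diketonate by the hindered ester may be slow. The fallback removes the ketone for the duration of the annulation; it sets out from 10 and comes back at 13. Reduction with NaBH4 (MeOH, 0 °C) gives the ring carbinol F6 (either epimer serves). The same double Claisen condensation with the lithium enolate of 11 then proceeds through the ring-opened diketone carbinol F7 to the bridged triketone carbinol F8. Oxidation of the bridging secondary alcohol (Dess–Martin periodinane, NaHCO3, CH2Cl2) returns to 13.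

3. Step 2. The tertiary cation next to the stereocentre may lose a proton reversibly and so erode the enantiomeric purity, and the lactone transposition may stop short of completion. The fallback avoids any cation; it sets out from 3 and comes back at 4. Saponification (LiOH, THF–H2O) gives (3S)-3-(hydroxymethyl)-4-methylpent-4-enoic acid F9, kept as its salt. Iodolactonization (I2, NaHCO3, MeCN–H2O; 5-exo attack of the carboxylate on the substituted alkene carbon) gives the iodolactone F10 as a mixture at the new, temporary centre. Radical deiodination (Bu3SnH, AIBN, benzene, 80 °C) gives the hydroxymethyl lactone F11, and Appel bromination (CBr4, PPh3, CH2Cl2) returns to 4.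

Further compounds
F1 | step 4 | dimethyl 2-{[(3S)-2,2-dimethyl-5-oxooxolan-3-yl]methyl}propanedioate | COC(=O)C(C[C@H]1CC(=O)OC1(C)C)C(=O)OC
F2 | step 4 | trimethyl 2-[(3S)-2,2-dimethyl-5-oxooxolan-3-yl]ethane-1,1,1-tricarboxylate | COC(=O)C(C[C@H]1CC(=O)OC1(C)C)(C(=O)OC)C(=O)OC
F3 | step 4 | dimethyl (3aS,6aS)-3,3-dimethyl-1,6-dioxohexahydro-1H-cyclopenta[c]furan-5,5-dicarboxylate | COC(=O)C1(C(=O)OC)C[C@@H]2C(C)(C)OC(=O)[C@@H]2C1=O
F4 | step 4 | dimethyl (3aS,6aS)-3,3,6a-trimethyl-1,6-dioxohexahydro-1H-cyclopenta[c]furan-5,5-dicarboxylate | COC(=O)C1(C(=O)OC)C[C@@H]2C(C)(C)OC(=O)[C@]2(C)C1=O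
F5 | step 4 | methyl (3aS,6aS)-3,3,6a-trimethyl-1,6-dioxohexahydro-1H-cyclopenta[c]furan-5-carboxylate (C5 epimers and enol) | COC(=O)C1C[C@@H]2C(C)(C)OC(=O)[C@]2(C)C1=O
F6 | step 6 | methyl (3aS,5R,6aS)-6-hydroxy-3,3,6a-trimethyl-5-(3-methylbut-2-en-1-yl)-1-oxohexahydro-1H-cyclopenta[c]furan-5-carboxylate (C6 epimers) | CC(C)=CC[C@@]1(C(=O)OC)C[C@@H]2C(C)(C)OC(=O)[C@]2(C)C1O
F7 | step 6 | the 5-hydroxy analogue of 12 (ring-opened diketone carbinol) | CC(C)=CC[C@@]1(C(=O)OC)C[C@H](C(C)(C)O)[C@](C)(C(=O)CC(=O)C(C)C)C1O
F8 | step 6 | the 8-hydroxy analogue of 13 (bridged triketone carbinol, C8 epimers) | CC(C)=CC[C@@]12C[C@H](C(C)(C)O)[C@@](C)(C1O)C(O)=C(C(=O)C(C)C)C2=O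
F9 | step 2 | (3S)-3-(hydroxymethyl)-4-methylpent-4-enoic acid | OC[C@@H](CC(=O)O)C(C)=C
F10 | step 2 | (4R)-4-(hydroxymethyl)-5-(iodomethyl)-5-methyloxolan-2-one (C5 epimers) | OC[C@H]1CC(=O)OC1(C)CI
F11 | step 2 | (4R)-4-(hydroxymethyl)-5,5-dimethyloxolan-2-one | OC[C@H]1CC(=O)OC1(C)C
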